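(The runs are calculated for substances that don't exist; scatter was added.)

I am asked for 4 readings of open intermediate in the flask, and I work from two earlier runs, birch and maple.

| flask | starting material | partner | capture agent | protic impurity | remark | time |
|---|---|---|---|---|---|---|
| birch | 0.13 M | 0.16 M | 0.060 M | 0.10 M | run made earlier |  |
| maple | 0.30 M | 0.16 M | 0.060 M | 0.10 M | run made earlier |  |
| flask | 0.20 M | 0.160 M | 0.0600 M | 0.100 M |  | 40 h |

- birch (time / h: open intermediate / %, target / %): 5.00: 23, 0; 10.0: 25, 0; 15.0: 24, 1; 20.0: 25, 2; 25.0: 22, 1; 30.0: 18, 2
- maple (time / h: open intermediate / %, target / %): 2.50: 17, 1; 4.00: 21, 0; 8.00: 28, 1; 12.0: 34, 0; 20.0: 41, 6; 30.0: 41, 7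

(readings scatter by 1.5 percentage points)

- amount of open intermediate in percent of the starting material charged, at 4.0 h, 12 h, 25 h and 40 h

- the numbers in the tables scatter with a standard deviation of 1.5 percentage points

I assume that starting material either opens or is quenched by protic impurity, the quench being pseudo-first-order in starting material at a given c(protic impurity), and that each capture agent removes one open intermediate. The flask then has two extremes. Once starting material and capture agent are both spent, open intermediate plus target come to 20.0% of the charge if the impurity has taken its whole charge, and to 70.0% if it has taken nothing. Where the flask lies depends on r, the c(protic impurity) at which opening and quench run equally fast.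

Each run yields a rough estimate of r if I suppose starting material and capture agent both spent at the chosen reading, and subtract that reading and the capture charge from the starting material. Maple at 30.0 h implies a quench of 0.0960 M, so r is 0.0634 M. Birch at 20.0 h implies 0.0349 M, so r is 0.222 M. These readings are rough, so I take their geometric mean, 0.118 M.

For the flask, the impurity consumed equals its charge times one minus exp(−(charge of starting material − impurity consumed)/r). Starting from the whole impurity charge, I get 0.0570 M, then 0.0701 M. One more round gives the quench toll, the starting material lost to protic impurity by the time starting material is used up: 0.0666 M. That leaves 0.0734 M, or 36.7% of the charge, for open intermediate plus target.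

The forecast gives 24%, 34%, 38% and 31%, the highest of these above my end budget, and it warns: “That late loss is the least certain part, since its mechanism and the capture agent's role remain unclear.”

The flask gives 20.6%, 30.2%, 30.5% and 28.3%.

    open intermediate + capture agent → trapped intermediate (k = 0.0272 M⁻¹ min⁻¹)
    starting material + protic impurity → quenched substrate (k = 0.0132 M⁻¹ min⁻¹)
    second intermediate → side product (k = 2.82 × 10⁻⁴ min⁻¹)
    open intermediate + second intermediate → target (k = 0.00180 M⁻¹ min⁻¹)
    2 second intermediate → homo product (k = 0.00310 M⁻¹ min⁻¹)
    starting material → open intermediate (k = 0.00139 min⁻¹)
    partner → second intermediate (k = 7.99 × 10⁻⁴ min⁻¹)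

The forecast is 7.5 points high at 25 h. At 40.0 h, quenched substrate stands at 35.1% of the charge, against my toll of 33.3%. A run of this flask without the quench step shows what this toll costs: open intermediate at that time is 56.4% rather than 28.3%. With the toll at zero, my budget for open intermediate plus target becomes 70.0%, and that run holds 56.4% as open intermediate.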